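A rate of 0.513 /h was what I took from the gamma run: the drain rate, isomer of the product gained per hour over the target standing in the flask, read between 4.00 h and 6.00 h.

| setting | gamma | midnight | winter | dusk |
|---|---|---|---|---|
| substrate | 10 mM | 20 mM | 20 mM | 20 mM |
| coupling partner | 40 mM | 40.0 mM | 40.0 mM | 40.0 mM |
| temperature | 90 °C | 90 °C | 65 °C | 115 °C |
| remark | run made earlier |  |  |  |
| time |  | 20 h | 20 h | 20 h |

gamma run (percent of the substrate charged)

| time / h | target / % | isomer of the product / % |
|---|---|---|
| 0.500 | 0 | 1.1 |
| 0.833 | 0 | 0 |
| 1.33 | 0.7 | 0.7 |
| 2.00 | 4.1 | 1.8 |
| 4.00 | 7.6 | 7.9 |
| 6.00 | 8.2 | 16.0 |

(each reading ± 1 percentage point)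

- what was read earlier has a scatter of 1 percentage point, one standard deviation
- the earlier runs do not show what temperature does; that part of a forecast is a guess

- the best flask by share of target in all that became target or isomer of the product; "all alike" if 1.5 percentage points covers them all (midnight / winter / dusk / all alike)
- share of target in all that became target or isomer of the product, midnight
- share of target in all that became target or isomer of the product, winter
- share of target in all that became target or isomer of the product, dusk

I ran midnight slowly in my head, in fractions of the charge. It holds twice the substrate of the gamma run at the same temperature, and I kept the drain rate for it.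

1. First instants. Up to 1.33 h the gamma readings barely left the scatter of 1 percentage point. I saw a lag and ignored it, as I ignored any slowing of the feed.

2. Early end. With a steady feed, target just made had had little time to leave, so in my reckoning the share started close to whole.

3. Middle. In the gamma run target stood at 7.6 %, then 8.2 %, while isomer of the product doubled. That step in target lay within the scatter of 1 point, so the readings could not tell a plateau from a slow climb; I reckoned as if what came in was leaving.

4. Late end. A target lifetime of 1.95 h was far shorter than the 20 h of midnight. The flask held 10.3 lifetimes, and the share tended to one over that count.

5. Join. The form (one minus exp(−count)) over count has both ends. At the last gamma reading it gave 31.0 % against a read 33.9 %, which is no test, since both come from the same readings. For midnight it gave 9.75 %.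

6. Temperature was a guess. I took cold to shrink the count and heat to raise it, so I bet on winter.

The forecast also named winter, with 10 % for midnight, 50 % for winter and 2 % for dusk, and called the winter figure “the most uncertain value”.

The flasks gave 9.80 % for midnight, 83.3 % for winter and 1.65 % for dusk, so winter was best.

    substrate + coupling partner → intermediate (k = 2.80 /M/h, Ea = 92.0 kJ/mol)
    intermediate → target (k = 0.220 /h, Ea = 125 kJ/mol)
    target ⇌ isomer of the product (K = 21.0, k = 0.570 /h, Ea = 123 kJ/mol, ΔH = 49.0 kJ/mol)
    (constants at 90 °C)

My 9.75 % stood beside 9.80 % for midnight. Winter's high share is kinetic control, not thermodynamic: left ten times as long, to 200 h, winter falls from 83.3 % to 26.6 %, so the time allowed is the main reason for its height. Now the neighbour, a flask like dusk kept at 90 °C: its 20 h again holds 10.3 lifetimes at my drain rate, which gives 9.75 %. The computed neighbour gives 9.80 %.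

The earlier runs and the new flask were computed with made-up constants, noise included.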